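**Plan**

- Retrosynthesis: the acetate and the two methyl esters come off last. The C12–C13 bond is then cut, which separates the complete decalin from a four-carbon Z-iodo enoate. In the decalin, the cuts are C8–C17, then the C12–O and C9–CO bonds of a temporary spiro-butyrolactone, then the ring bonds C9–C10 and C4–C5, and finally C6–C7.
- Forward: C6–C7 is made by dianion alkylation of acetylbutyrolactone with geranyl bromide. Acid-initiated bicyclisation closes ring A (C4–C5), then ring B (C9–C10). HCl opens the lactone with loss of CO2 and leaves C12 as CH2Cl. C17 enters by carbonylation of the C7=C8 enol triflate. C6 oxidation and reductive transposition give C6=C7. Coupling, ester hydrolysis and acetylation finish the route.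
- Feature that allows the union: C12 leaves the lactone as an electrophilic CH2Cl two carbons from C9, and C13 is the electrophilic β-carbon of the C15 enoate. Zinc insertion reverses the polarity of C12. Iodine held cis to the C15 carbonyl on C13 is replaced with retention, so C12 ends cis to C15 (13E).
- Stereochemistry: C5 and C10 come from the enantioface of protonation and the chair–chair fold of the E-alkene (trans ring fusion). C9 is set by acid equilibration next to the C8 ketone. C8 is set by suprafacial hydrogen transfer from a C6 diazene on the methyl face. 13E comes from anti-hydroiodination and retentive coupling.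

Key step: step 11

Remark: labdane numbering is used; "methyl face" is the decalin face that carries the C10 methyl and "H5 face" the opposite one; the C9 configuration of 4 and 5 is not controlled and is drawn arbitrarily because step 3 erases it, and 10 is drawn as the E-hydrazone.

**Route**

Step 1
Reactants: 1 α-acetyl-γ-butyrolactone; 2 geranyl bromide
Product: 3 acyclic keto lactone
Conditions: NaH, THF, 0 °C; n-BuLi, 0 °C; then 2, 0 °C → rt; aq. HCl work-up
Reagents that add atoms: none
Why: Dianion γ-alkylation of a 1,3-dicarbonyl compound: the second, more basic carbanion on the acetyl methyl (C7) should be alkylated by the allylic bromide in an SN2 reaction that keeps the E geometry of the future C5=C10 alkene, and the only stereocentre (C9) is enolisable and of no consequence.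

Step 2
Reactants: 3 acyclic keto lactone
Product: 4 spiro keto lactone
Conditions: SnCl4 (1.0 equiv), toluene, −78 °C; then (S)-2-(2-fluorobenzyloxy)-2'-hydroxy-1,1'-binaphthyl·SnCl4 (2 equiv, the binaphthol enantiomer that leads to the 5R series), −78 °C, 2 d; then SnCl4, CH2Cl2, −78 → 0 °C
Reagents that add atoms: none
Why: Proposed new method: the tin-bound binaphthol proton (a Lewis-acid-assisted chiral Brønsted acid) should protonate one enantioface of the terminal trisubstituted alkene of the chair–chair folded chain, after which antiperiplanar cation–olefin addition closes ring A (C5 onto C4, 6-endo) and the tin-chelated enol carbon C9 closes ring B onto the C10 cation (6-endo), the E-C5=C10 alkene giving the trans fusion and the protonation face fixing C5 and C10; the closest known reaction types are the enantioselective cyclisation of homofarnesol-type polyenes by such chiral acids (first ring closure enantio-determining, completion with achiral acid) and the racemic SnCl4 cyclisation of geranylated acetoacetates, and the untested element, a chelating 1,3-dicarbonyl terminator beside the chiral acid, is met by saturating it with SnCl4 beforehand.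

Step 3
Reactants: 4 spiro keto lactone
Product: 6 chloro ketone, via keto acid 5 (not isolated)
Conditions: conc. HCl, AcOH, 100 °C
Reagents that add atoms: hydrogen chloride, Cl
Why: Acid-mediated chloride opening of an α-acyl lactone at its O–CH2 carbon (the classical acetylbutyrolactone to 5-chloro-2-pentanone conversion) followed by β-keto acid decarboxylation, with C9 set by acid-catalysed equilibration next to the ketone to the equatorial epimer (arm on the methyl face).

Step 4
Reactants: 6 chloro ketone
Product: 7 enol triflate
Conditions: KN(SiMe3)2, THF, −78 °C; N-(5-chloro-2-pyridyl)bis(trifluoromethanesulfonimide), −78 °C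
Reagents that add atoms: N-(5-chloro-2-pyridyl)bis(trifluoromethanesulfonimide), FC(F)(F)S(=O)(=O)N(c1ccc(Cl)cn1)S(=O)(=O)C(F)(F)F
Why: Enol triflate formation under kinetic control: the bulky amide should remove a proton from the C7 methylene and not the tertiary, neopentyl C9–H, and fast O-sulfonylation at −78 °C should outrun alkylation of the enolate by the pendant chloride.

Step 5
Reactants: 7 enol triflate
Product: 8 conjugated ester
Conditions: Pd(OAc)2 (5 mol %), PPh3, CO (1 atm), MeOH, Et3N, DMF, 60 °C
Reagents that add atoms: carbon monoxide, [C-]#[O+]; methanol, CO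
Why: Palladium-catalysed methoxycarbonylation of an enol triflate (oxidative addition, CO insertion, methanolysis of the acylpalladium) installs C17, and the primary alkyl chloride is inert to zerovalent palladium under these conditions.

Step 6
Reactants: 8 conjugated ester
Product: 9 oxo ester
Conditions: Rh2(cap)4 (1 mol %, cap = caprolactamate), t-BuOOH (70 % aq., 5 equiv), 1,2-dichloroethane, 40 °C
Reagents that add atoms: tert-butyl hydroperoxide, CC(C)(C)OO
Why: Allylic C–H oxidation by tert-butylperoxyl radicals, known to turn cyclohex-1-enecarboxylates into their 3-oxo derivatives, should take the γ-methylene C6 (its radical is delocalised onto C8 and the ester) and not the hindered, cross-conjugated tertiary C9–H.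

Step 7
Reactants: 9 oxo ester
Product: 10 tosylhydrazone
Conditions: TsNHNH2, MeOH, AcOH (cat.), 50 °C
Reagents that add atoms: 4-methylbenzenesulfonohydrazide, Cc1ccc(cc1)S(=O)(=O)NN
Why: Acid-catalysed hydrazone condensation at the C6 ketone, with the sulfonamide nitrogen turned away from the crowded C5 side.

Step 8
Reactants: 10 tosylhydrazone
Product: 12 chloro ester, via allylic diazene 11 (not isolated)
Conditions: catecholborane, CHCl3, 0 °C → rt; then NaOAc·3H2O, 60 °C
Reagents that add atoms: none
Why: Reductive alkene transposition through an allylic diazene (catecholborane reduction of an enone tosylhydrazone): hydride should reach C6 from the H5 face because the methyl face is screened by the axial methyls on C4 and C10, acetate-induced loss of sulfinate leaves the diazene on the methyl face, and its retro-ene loss of N2 passes hydrogen suprafacially to C8 on the methyl face while the alkene moves to C6=C7, which sets C8 (ester on the H5 face, trans to the C9 arm) without an enolate.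

Step 9
Reactants: 13 methyl 4-hydroxybut-2-ynoate
Product: 14 hydroxy iodide
Conditions: NaI, AcOH, 70 °C
Reagents that add atoms: sodium iodide, [Na+].[I-]
Why: anti-Hydroiodination of an ynoate (conjugate addition of iodide, protonation anti to iodine) should give the Z-iodide with iodine cis to the ester, so the hydroxymethyl group is trans to the ester and cannot lactonise.

Step 10
Reactants: 14 hydroxy iodide
Product: 15 silyl iodide
Conditions: Et3SiCl, imidazole, CH2Cl2, 0 °C
Reagents that add atoms: chlorotriethylsilane, CC[Si](Cl)(CC)CC
Why: Silyl ether protection of the primary alcohol so that it cannot protonate the organozinc reagent in the coupling.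

Step 11
Reactants: 12 chloro ester; 15 silyl iodide
Product: 18 hydroxy diester, via alkylzinc chloride 16 (not isolated), via silyl ether 17 (not isolated)
Conditions: Zn dust, I2 (5 mol %), LiBr, DMA, 80 °C; then 15, Pd(OAc)2 (3 mol %), SPhos (6 mol %), THF, rt; then 1 M HCl, THF, 0 °C
Reagents that add atoms: none
Why: Zinc (activated by I2, with bromide exchange) should insert into the primary C12–Cl bond, which reverses the polarity of the carbon that left the lactone as an electrophile and gives alkylzinc 16 without touching the C17 ester, the C6=C7 alkene or C8–H. Zerovalent palladium then adds oxidatively to the C13–I bond of 15 with retention, the alkyl group passes from zinc to palladium, reductive elimination forms the C12–C13 bond, and dilute acid removes the triethylsilyl group. The closest known reaction type is the Negishi coupling of a primary alkylzinc halide with a (Z)-β-iodo enoate. No ring is closed and no stereocentre is created; the only stereochemical element, the C13=C14 geometry, is carried over from 15, so that C12 takes the place of iodine cis to the C15 carbonyl (13E). The step needs retention of that geometry and reductive elimination faster than β-hydride elimination; palladium (whose alkenyl complexes keep their configuration) and the bulky biarylphosphine should secure both, and the iodine on the enoate β-carbon makes oxidative addition fast enough to outrun conjugate addition. The four existing stereocentres should survive because the organozinc is weakly basic and the medium is neutral.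

Step 12
Reactants: 18 hydroxy diester
Product: 19 hydroxy diacid
Conditions: Me3SnOH, 1,2-dichloroethane, 80 °C; then aq. HCl work-up
Reagents that add atoms: trimethyltin hydroxide, C[Sn](C)(C)O
Why: Trimethyltin hydroxide ester hydrolysis should cleave both methyl esters under nearly neutral conditions that do not move the C6=C7 alkene into conjugation, and C8 already holds the thermodynamically preferred equatorial configuration.

Step 13
Reactants: 19 hydroxy diacid
Product: 20 target acid
Conditions: Ac2O, pyridine, DMAP (cat.), CH2Cl2, 0 °C; then H2O
Reagents that add atoms: acetic anhydride, CC(=O)OC(C)=O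
Why: O-Acetylation of the primary allylic alcohol; mixed anhydrides formed at the two acids are hydrolysed in the aqueous work-up, and the hydroxy acid cannot lactonise because C16 is trans to C15.

**Compound list**

1 | α-acetyl-γ-butyrolactone (3-acetyloxolan-2-one) | CC(=O)C1CCOC1=O | starting material
2 | geranyl bromide, (2E)-1-bromo-3,7-dimethylocta-2,6-diene | CC(C)=CCC/C(C)=C/CBr | starting material
3 | acyclic keto lactone, 3-[(4E)-5,9-dimethyldeca-4,8-dienoyl]oxolan-2-one | CC(C)=CCC/C(C)=C/CCC(=O)C1CCOC1=O | intermediate
4 | spiro keto lactone: 4,4,10-trimethyl-trans-decalin-8-one (H5 on the face opposite to the C10 methyl) whose C9 is the spiro α-carbon of a γ-butyrolactone (C9–C11H2–C12H2–O–CO) | C1COC(=O)[C@]12C(=O)CC[C@@H]3C(C)(C)CCC[C@@]23C | intermediate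
5 | keto acid: 9-carboxy-9-(2-chloroethyl)-4,4,10-trimethyl-trans-decalin-8-one | OC(=O)[C@@]1(CCCl)C(=O)CC[C@@H]2C(C)(C)CCC[C@@]12C | intermediate
6 | chloro ketone: 9-(2-chloroethyl)-4,4,10-trimethyl-trans-decalin-8-one, arm equatorial on the methyl face, H9 and H5 on the opposite face | ClCC[C@@H]1C(=O)CC[C@@H]2C(C)(C)CCC[C@@]12C | intermediate
7 | enol triflate: C7=C8 enol trifluoromethanesulfonate of 6 | ClCC[C@@H]1C(OS(=O)(=O)C(F)(F)F)=CC[C@@H]2C(C)(C)CCC[C@@]12C | intermediate
8 | conjugated ester: methyl 9-(2-chloroethyl)-4,4,10-trimethyl-Δ7-octalin-8-carboxylate (stereocentres as in 6) | ClCC[C@@H]1C(C(=O)OC)=CC[C@@H]2C(C)(C)CCC[C@@]12C | intermediate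
9 | oxo ester: 6-oxo derivative of 8 (C6 ketone, C7=C8, C8–CO2Me) | ClCC[C@@H]1C(C(=O)OC)=CC(=O)[C@@H]2C(C)(C)CCC[C@@]12C | intermediate
10 | tosylhydrazone: (E)-N-tosylhydrazone of the C6 ketone of 9 | ClCC[C@@H]1C(C(=O)OC)=C/C(=N\NS(=O)(=O)c3ccc(C)cc3)[C@@H]2C(C)(C)CCC[C@@]12C | intermediate
11 | allylic diazene: C6–N=NH on the methyl face, C7=C8 and C8–CO2Me as in 8 | ClCC[C@@H]1C(C(=O)OC)=C[C@H](N=N)[C@@H]2C(C)(C)CCC[C@@]12C | intermediate
12 | chloro ester: methyl (5R,8S,9R,10S)-9-(2-chloroethyl)-4,4,10-trimethyl-Δ6-octalin-8-carboxylate, CO2Me on the H5 face, H8 on the methyl face | ClCC[C@@H]1[C@@H](C(=O)OC)C=C[C@@H]2C(C)(C)CCC[C@@]12C | intermediate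
13 | methyl 4-hydroxybut-2-ynoate | COC(=O)C#CCO | starting material
14 | hydroxy iodide: methyl (2Z)-4-hydroxy-3-iodobut-2-enoate | COC(=O)/C=C(\I)CO | intermediate
15 | silyl iodide: methyl (2Z)-3-iodo-4-(triethylsilyloxy)but-2-enoate | COC(=O)/C=C(\I)CO[Si](CC)(CC)CC | intermediate
16 | alkylzinc chloride: C12–ZnCl derivative of 12 (halide on zinc exchangeable) | Cl[Zn]CC[C@@H]1[C@@H](C(=O)OC)C=C[C@@H]2C(C)(C)CCC[C@@]12C | intermediate
17 | silyl ether: 16-O-triethylsilyl ether of 18 | CC[Si](CC)(CC)OC/C(=C/C(=O)OC)CC[C@@H]1[C@@H](C(=O)OC)C=C[C@@H]2C(C)(C)CCC[C@@]12C | intermediate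
18 | hydroxy diester: dimethyl (5R,8S,9R,10S,13E)-16-hydroxylabda-6,13-diene-15,17-dioate | OC/C(=C/C(=O)OC)CC[C@@H]1[C@@H](C(=O)OC)C=C[C@@H]2C(C)(C)CCC[C@@]12C | intermediate
19 | hydroxy diacid: (5R,8S,9R,10S,13E)-16-hydroxylabda-6,13-diene-15,17-dioic acid | OC/C(=C/C(=O)O)CC[C@@H]1[C@@H](C(=O)O)C=C[C@@H]2C(C)(C)CCC[C@@]12C | intermediate
20 | target acid: (5R,8S,9R,10S,13E)-16-acetoxylabda-6,13-diene-15,17-dioic acid (an ent-labdane; C10 methyl and C9 chain on one face, H5, H9 and the C8 carboxyl on the other) | CC(=O)OC/C(=C/C(=O)O)CC[C@@H]1[C@@H](C(=O)O)C=C[C@@H]2C(C)(C)CCC[C@@]12C | target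

**Step count and risks**

Total: 13 steps. Longest linear sequence: 11 steps (steps 1–8 and 11–13); steps 9 and 10 prepare the iodide.

Steps most likely to fail:

1. Step 2 (labelled step). The 1,3-dicarbonyl terminator may strip SnCl4 from the chiral acid, so that protonation is poorly face-selective or an achiral background cyclisation takes over; ring B may also close through oxygen. The fallback uses known chemistry (racemic cyclisation, then resolution of the ketone through diastereomeric ketals) and sets out from 3. SnCl4 alone in CH2Cl2 at 0 °C should give 4 as a racemate, that is, together with the mirror-image spiro keto lactone F1. The conditions of step 3 then give 6 together with the mirror-image chloro ketone F3, through the mirror-image keto acid F2, which is not isolated. Ketalisation of the mixture with (1R,2R)-hydrobenzoin (TsOH, benzene, reflux with removal of water) gives two diastereomers, the hydrobenzoin ketal of 6 F4 and the hydrobenzoin ketal of the mirror-image ketone F5, to be separated by chromatography or crystallisation. Hydrolysis of F4 (aq. HCl, THF) returns enantiopure 6, where the route is rejoined.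

2. Step 7. Condensation at the hindered C6 carbonyl may be slow, and the hydrazide may instead add in conjugate fashion to the doubly activated C7=C8 bond, or the hydrazone may cyclise to a pyrazoline. The fallback sets out from 9 and bypasses steps 7 and 8. Luche reduction (NaBH4, CeCl3·7H2O, MeOH, −78 °C, hydride from the H5 face) should give the 6-hydroxy enoate F6 with the hydroxyl on the methyl face. Hydroxyl-directed hydrogenation ([Ir(cod)(PCy3)(py)]PF6, H2, CH2Cl2) should add hydrogen to the methyl face of C7=C8 and give the saturated hydroxy ester F7 with H8 on the methyl face. syn-Dehydration with methyl N-(triethylammoniosulfonyl)carbamate (toluene, 60 °C) can use only the C7 hydrogen cis to the hydroxyl, since H5 is trans, and should give 12, where the route is rejoined.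

3. Step 11. Zinc insertion into the primary chloride may be slow or incomplete, the organozinc may be protonated, or β-hydride elimination may follow transmetalation. The fallback is a B-alkyl Suzuki–Miyaura route that sets out from 12. Sodium phenylselenide ((PhSe)2, NaBH4, EtOH) should displace chloride to give the phenyl selenide F8. Oxidation (H2O2, pyridine, CH2Cl2, 0 °C → rt) with syn-elimination should give the C9-vinyl ester F9. 9-BBN (THF, rt) should hydroborate only the terminal alkene to give the B-alkyl-9-BBN F10, which is coupled in the same flask with the free alcohol 14 (Pd(dppf)Cl2, AsPh3, Cs2CO3, DMF/H2O, rt) to give 18, where the route is rejoined.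

Further compounds
F1 | step 2 | mirror-image spiro keto lactone (enantiomer of 4) | C1COC(=O)[C@@]12C(=O)CC[C@H]3C(C)(C)CCC[C@]23C
F2 | step 2 | mirror-image keto acid (enantiomer of 5) | OC(=O)[C@]1(CCCl)C(=O)CC[C@H]2C(C)(C)CCC[C@]12C
F3 | step 2 | mirror-image chloro ketone (enantiomer of 6) | ClCC[C@H]1C(=O)CC[C@H]2C(C)(C)CCC[C@]12C
F4 | step 2 | hydrobenzoin ketal of 6 ((4R,5R)-4,5-diphenyl-1,3-dioxolane at C8) | ClCC[C@@H]1C3(O[C@H](c4ccccc4)[C@@H](c4ccccc4)O3)CC[C@@H]2C(C)(C)CCC[C@@]12C
F5 | step 2 | hydrobenzoin ketal of the mirror-image ketone | ClCC[C@H]1C3(O[C@H](c4ccccc4)[C@@H](c4ccccc4)O3)CC[C@H]2C(C)(C)CCC[C@]12C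
F6 | step 7 | 6-hydroxy enoate (hydroxyl on the methyl face, C7=C8) | ClCC[C@@H]1C(C(=O)OC)=C[C@H](O)[C@@H]2C(C)(C)CCC[C@@]12C
F7 | step 7 | saturated hydroxy ester (H8 and 6-OH on the methyl face) | ClCC[C@@H]1[C@@H](C(=O)OC)C[C@H](O)[C@@H]2C(C)(C)CCC[C@@]12C
F8 | step 11 | phenyl selenide (C12–SePh analogue of 12) | c3ccccc3[Se]CC[C@@H]1[C@@H](C(=O)OC)C=C[C@@H]2C(C)(C)CCC[C@@]12C
F9 | step 11 | C9-vinyl ester (C11=C12 alkene) | C=C[C@@H]1[C@@H](C(=O)OC)C=C[C@@H]2C(C)(C)CCC[C@@]12C
F10 | step 11 | B-alkyl-9-BBN (C12 bound to boron) | C1CC2CCCC(C1)B2CC[C@@H]3[C@@H](C(=O)OC)C=C[C@@H]4C(C)(C)CCC[C@@]34C
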